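**Retrosynthetic overview**

1. Working numbers: C1 (oxolane carbon with isopropyl)–C2=C3–C4(OH)(CH3)–C5–C6(=O)–C7–C8(CH3)–C9–C10–C11(OCHO)–C12 (oxolane carbon with methyl); C13 and C14 are the oxolane CH2 groups. The formate is put on last.
2. Feature used: the β-methyl ketone C6(=O)–C7H2–C8H(CH3) inside the 14-membered carbocycle. With C6 as carbinol and C7=C8 as alkene it is the sum of an aldehyde carbon, a terminal alkyne and a methyl group. C6–C7 (ring closure) and C8–CH3 are therefore cut together: nickel-catalysed alkylative macrocyclisation of an acyclic ynal with Me2Zn, then oxidation and asymmetric conjugate reduction (C8).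
3. Ynal: the C6 aldehyde comes from an allyl group (C4 set by asymmetric allylboration of the C2=C3–C4 enone, itself from a Wittig reaction at C2). The C7≡C8 alkyne comes from a butynyl Grignard reagent added to a C11 Weinreb amide; C11 is set by CBS reduction.
4. The oxolane with both quaternary centres C1 and C12 and cis arms comes from (R)-terpinen-4-ol: epoxidation and transannular etherification to the 7-oxanorbornane (1,4-cineole frame), then oxidative cleavage of its C2–C11 bridge.
5. Ring order: oxolane (step 1; the six-membered carbocycle of the terpene is cut in step 4), then the 14-membered carbocycle (step 13).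

Key step: step 13

Remark: (R)-(−)-terpinen-4-ol is taken as purchasable in high enantiomeric purity; a lot of lower ee would be enriched by crystallisation at the stage of alcohol 3.

**Route**

Step 1
Reactants: 1 (R)-(−)-terpinen-4-ol
Product: 3 (1S,2R,4R)-1-methyl-4-(propan-2-yl)-7-oxabicyclo[2.2.1]heptan-2-ol, via (1S,2R,4R)-1,2-epoxy-p-menthan-4-ol 2 (not isolated)
Conditions: VO(acac)2 (1 mol %), tBuOOH, toluene, 40 °C; then TsOH·H2O (cat.), 25 °C
Reagents that add atoms: tert-butyl hydroperoxide, CC(C)(C)OO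
Why: Hydroxyl-directed vanadium-catalysed epoxidation puts the epoxide on the face of the tertiary hydroxyl, and acid-catalysed intramolecular epoxide opening at the methyl-bearing carbon (known for this terpene) closes the oxolane as a 7-oxanorbornane, so that C1 is kept from 1 and C12 is fixed by the bridged ring with the two future arms (C2 and C11) necessarily cis.

Step 2
Reactants: 3 (1S,2R,4R)-1-methyl-4-(propan-2-yl)-7-oxabicyclo[2.2.1]heptan-2-ol
Product: 4 (1S,4R)-1-methyl-4-(propan-2-yl)-7-oxabicyclo[2.2.1]heptan-2-one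
Conditions: nPr4N[RuO4] (5 mol %), NMO, 4 Å MS, CH2Cl2, 25 °C
Reagents that add atoms: none
Why: Ley–Griffith oxidation of a secondary alcohol to the ketone, with no stereocentre involved.

Step 3
Reactants: 4 (1S,4R)-1-methyl-4-(propan-2-yl)-7-oxabicyclo[2.2.1]heptan-2-one
Product: 5 trimethyl{[(1S,4S)-1-methyl-4-(propan-2-yl)-7-oxabicyclo[2.2.1]hept-2-en-2-yl]oxy}silane
Conditions: LiN(iPr)2, THF, −78 °C; TMSCl, −78 → 0 °C
Reagents that add atoms: chlorotrimethylsilane, C[Si](C)(C)Cl
Why: Kinetic enolate O-silylation; only the CH2 α-carbon carries hydrogens (the other α-carbon is the bridgehead), so a single silyl enol ether can form.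

Step 4
Reactants: 5 trimethyl{[(1S,4S)-1-methyl-4-(propan-2-yl)-7-oxabicyclo[2.2.1]hept-2-en-2-yl]oxy}silane
Product: 6 (2S,5S)-5-formyl-2-methyl-5-(propan-2-yl)oxolane-2-carboxylic acid
Conditions: O3, CH2Cl2, −78 °C; Me2S, −78 → 25 °C; aqueous work-up
Reagents that add atoms: ozone, [O-][O+]=O
Why: Ozonolysis of the silyl enol ether cuts the C2–C11 bridge into an aldehyde (C2) and, after loss of silicon, a carboxylic acid (C11); both quaternary centres are untouched, so the two differentiated arms stay cis on the oxolane.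

Step 5
Reactants: 6 (2S,5S)-5-formyl-2-methyl-5-(propan-2-yl)oxolane-2-carboxylic acid
Product: 7 (2S,5S)-2-methyl-5-[(1E)-3-oxobut-1-en-1-yl]-5-(propan-2-yl)oxolane-2-carboxylic acid
Conditions: Ph3P=CHC(O)CH3 (2.2 equiv), toluene, 90 °C
Reagents that add atoms: 1-(triphenylphosphoranylidene)propan-2-one, CC(=O)C=P(c1ccccc1)(c1ccccc1)c1ccccc1
Why: Wittig olefination with a stabilised ylide should give the (E)-enone (C2=C3) from the non-enolisable α-alkoxy aldehyde, the second equivalent of ylide only buffering the carboxylic acid.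

Step 6
Reactants: 7 (2S,5S)-2-methyl-5-[(1E)-3-oxobut-1-en-1-yl]-5-(propan-2-yl)oxolane-2-carboxylic acid
Product: 9 (2S,5S)-N-methoxy-N,2-dimethyl-5-[(1E)-3-oxobut-1-en-1-yl]-5-(propan-2-yl)oxolane-2-carboxamide, via acyl imidazole 8 (not isolated)
Conditions: CDI, CH2Cl2, 25 °C; then MeNH(OMe)·HCl, 25 °C
Reagents that add atoms: N,O-dimethylhydroxylamine hydrochloride, CNOC.Cl; 1,1'-carbonyldiimidazole, O=C(n1ccnc1)n1ccnc1 (imidazole of 8 only)
Why: Weinreb amide formation through the acyl imidazole, the released imidazole taking up HCl and the enone being inert to the weakly nucleophilic hydroxylamine.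

Step 7
Reactants: 9 (2S,5S)-N-methoxy-N,2-dimethyl-5-[(1E)-3-oxobut-1-en-1-yl]-5-(propan-2-yl)oxolane-2-carboxamide
Product: 10 (2S,5S)-5-[(1E,3S)-3-hydroxy-3-methylhexa-1,5-dien-1-yl]-N-methoxy-N,2-dimethyl-5-(propan-2-yl)oxolane-2-carboxamide
Conditions: 2-allyl-1,3,2-dioxaborinane, (S)-3,3'-Br2-BINOL (15 mol %), tBuOH, toluene, 25 °C
Reagents that add atoms: 2-allyl-1,3,2-dioxaborinane, C=CCB1OCCCO1
Why: Chiral-diol-catalysed asymmetric allylboration of an alkenyl methyl ketone proceeds 1,2 through a chair transition state on the diol-bound boronate; the diol antipode is the one that, on a model aryl methyl ketone, delivers allyl to the Si face of C4=O (giving 4S), and the Weinreb amide does not react with allylboronates.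

Step 8
Reactants: 10 (2S,5S)-5-[(1E,3S)-3-hydroxy-3-methylhexa-1,5-dien-1-yl]-N-methoxy-N,2-dimethyl-5-(propan-2-yl)oxolane-2-carboxamide; 11 (4-bromobut-1-yn-1-yl)trimethylsilane
Product: 13 1-[(2S,5S)-5-[(1E,3S)-3-hydroxy-3-methylhexa-1,5-dien-1-yl]-2-methyl-5-(propan-2-yl)oxolan-2-yl]-5-(trimethylsilyl)pent-4-yn-1-one, via [4-(trimethylsilyl)but-3-yn-1-yl]magnesium bromide 12 (not isolated)
Conditions: 11, Mg, THF, 25 °C; then 10, THF, 0 °C; aq. NH4Cl
Reagents that add atoms: magnesium, [Mg] (in 12 only)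
Why: Grignard acylation of a Weinreb amide stops at the ketone through the magnesium chelate of the tetrahedral intermediate, one further equivalent of 12 being consumed by the tertiary hydroxyl.

Step 9
Reactants: 13 1-[(2S,5S)-5-[(1E,3S)-3-hydroxy-3-methylhexa-1,5-dien-1-yl]-2-methyl-5-(propan-2-yl)oxolan-2-yl]-5-(trimethylsilyl)pent-4-yn-1-one
Product: 14 (1R)-1-[(2S,5S)-5-[(1E,3S)-3-hydroxy-3-methylhexa-1,5-dien-1-yl]-2-methyl-5-(propan-2-yl)oxolan-2-yl]-5-(trimethylsilyl)pent-4-yn-1-ol
Conditions: (S)-2-methyl-CBS-oxazaborolidine (0.5 equiv), catecholborane, toluene, −78 °C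
Reagents that add atoms: none
Why: CBS reduction, in which the quaternary oxolane carbon C12 is the large and the C10 methylene the small ketone substituent, so the (S)-catalyst should deliver hydride to the face giving 11R, while catecholborane at low temperature leaves alkene and alkyne alone.

Step 10
Reactants: 14 (1R)-1-[(2S,5S)-5-[(1E,3S)-3-hydroxy-3-methylhexa-1,5-dien-1-yl]-2-methyl-5-(propan-2-yl)oxolan-2-yl]-5-(trimethylsilyl)pent-4-yn-1-ol
Product: 15 (1R)-1-[(2S,5S)-5-[(1E,3S)-3-hydroxy-3-methylhexa-1,5-dien-1-yl]-2-methyl-5-(propan-2-yl)oxolan-2-yl]pent-4-yn-1-ol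
Conditions: K2CO3, MeOH, 25 °C
Reagents that add atoms: none
Why: Base-mediated methanolysis of the alkynyl C–Si bond (protodesilylation) frees the terminal alkyne needed for the key step.

Step 11
Reactants: 15 (1R)-1-[(2S,5S)-5-[(1E,3S)-3-hydroxy-3-methylhexa-1,5-dien-1-yl]-2-methyl-5-(propan-2-yl)oxolan-2-yl]pent-4-yn-1-ol
Product: 16 (2S,5S)-5-methyl-2-[(1E,3S)-3-methyl-3-[(triethylsilyl)oxy]hexa-1,5-dien-1-yl]-2-(propan-2-yl)-5-[(1R)-1-[(triethylsilyl)oxy]pent-4-yn-1-yl]oxolane
Conditions: TESOTf, 2,6-lutidine, CH2Cl2, −78 → 0 °C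
Reagents that add atoms: triethylsilyl trifluoromethanesulfonate, CC[Si](CC)(CC)OS(=O)(=O)C(F)(F)F
Why: Silyl triflate silylation protects the hindered secondary C11 hydroxyl and the tertiary C4 hydroxyl in one operation, so that the β-oxygenated aldehyde of step 12 cannot undergo retro-aldol cleavage and Me2Zn is not consumed in step 13.

Step 12
Reactants: 16 (2S,5S)-5-methyl-2-[(1E,3S)-3-methyl-3-[(triethylsilyl)oxy]hexa-1,5-dien-1-yl]-2-(propan-2-yl)-5-[(1R)-1-[(triethylsilyl)oxy]pent-4-yn-1-yl]oxolane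
Product: 17 (3S,4E)-3-methyl-5-[(2S,5S)-5-methyl-2-(propan-2-yl)-5-[(1R)-1-[(triethylsilyl)oxy]pent-4-yn-1-yl]oxolan-2-yl]-3-[(triethylsilyl)oxy]pent-4-enal
Conditions: OsO4 (2 mol %), NaIO4, 2,6-lutidine, dioxane/H2O, 25 °C
Reagents that add atoms: osmium tetroxide, O=[Os](=O)(=O)=O (catalytic oxygen carrier); sodium periodate, [Na+].[O-][I](=O)(=O)=O
Why: Lemieux–Johnson cleavage should take the monosubstituted terminal alkene selectively, because the C2=C3 alkene lies between two fully substituted carbons and the alkyne is far less reactive towards OsO4.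

Step 13
Reactants: 17 (3S,4E)-3-methyl-5-[(2S,5S)-5-methyl-2-(propan-2-yl)-5-[(1R)-1-[(triethylsilyl)oxy]pent-4-yn-1-yl]oxolan-2-yl]-3-[(triethylsilyl)oxy]pent-4-enal
Product: 18 (1S,2R,5E,9S,10E,12S)-1,5,9-trimethyl-12-(propan-2-yl)-2,9-bis[(triethylsilyl)oxy]-15-oxabicyclo[10.2.1]pentadeca-5,10-dien-7-ol (both epimers at the carbinol carbon C6)
Conditions: Ni(cod)2 (20 mol %), IMes·HCl (20 mol %), KOtBu (20 mol %), Me2Zn (3 equiv), THF, 0 → 25 °C, slow addition of 17 (final 2 mM)
Reagents that add atoms: dimethylzinc, C[Zn]C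
Why: Proposed new method: zerovalent nickel couples the aldehyde C6=O and the terminal alkyne oxidatively to an oxanickelacyclopentene (C6–C7 bond), Me2Zn opens it by Zn–O/Ni–CH3 exchange, and C(sp2)–CH3 reductive elimination puts the methyl on C8 syn to the new C–C bond, which gives the (E)-trisubstituted alkene and returns the catalyst. The closest known reaction types are the nickel-catalysed three-component alkylative coupling of aldehydes, terminal alkynes and organozinc reagents (known between molecules and for small rings) and the nickel/carbene-catalysed reductive macrocyclisation of terminal ynals with silanes; joining organozinc methyl transfer to macrocyclisation is the new element. The 14-membered carbocycle closes in the endo mode, the aldehyde carbon bonding to the unsubstituted alkyne terminus C7, which is the intrinsic regiochemistry of terminal alkynes with a small ligand such as IMes. The only new stereocentre, the C6 carbinol, is not controlled and is erased in step 14, while the alkene geometry follows from the syn addition across the alkyne. The step needs regioselectivity (C7, not C8) and chemoselectivity over direct methyl addition to the aldehyde and over alkyne oligomerisation; these should be secured by the terminal alkyne, the low uncatalysed reactivity of Me2Zn towards aldehydes, slow addition at high dilution, and the cis-2,5-disubstituted oxolane, which turns both chains to the same face and brings C6 and C7 within reach.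

Step 14
Reactants: 18 (1S,2R,5E,9S,10E,12S)-1,5,9-trimethyl-12-(propan-2-yl)-2,9-bis[(triethylsilyl)oxy]-15-oxabicyclo[10.2.1]pentadeca-5,10-dien-7-ol
Product: 19 (1S,2R,5E,9S,10E,12S)-1,5,9-trimethyl-12-(propan-2-yl)-2,9-bis[(triethylsilyl)oxy]-15-oxabicyclo[10.2.1]pentadeca-5,10-dien-7-one
Conditions: nPr4N[RuO4] (5 mol %), NMO, 4 Å MS, CH2Cl2, 25 °C
Reagents that add atoms: none
Why: Ley–Griffith oxidation of the allylic alcohol should converge both C6 epimers on one (E)-enone without touching the silyl ethers.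

Step 15
Reactants: 19 (1S,2R,5E,9S,10E,12S)-1,5,9-trimethyl-12-(propan-2-yl)-2,9-bis[(triethylsilyl)oxy]-15-oxabicyclo[10.2.1]pentadeca-5,10-dien-7-one
Product: 20 (1S,2R,5S,9S,10E,12S)-1,5,9-trimethyl-12-(propan-2-yl)-2,9-bis[(triethylsilyl)oxy]-15-oxabicyclo[10.2.1]pentadec-10-en-7-one
Conditions: Cu(OAc)2·H2O (5 mol %), (R)-DTBM-SEGPHOS (5 mol %), (EtO)2MeSiH, tBuOH, toluene, 0 °C
Reagents that add atoms: none
Why: Ligated CuH asymmetric conjugate reduction of a β,β-disubstituted (E)-enone: hydride adds to one face of C8 under ligand control (antipode fixed on a model (E)-enone so that 8S results, the large ring behaving like an open-chain enone), tBuOH protonates the enolate at C7, and the hindered isolated C2=C3 alkene is not a substrate.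

Step 16
Reactants: 20 (1S,2R,5S,9S,10E,12S)-1,5,9-trimethyl-12-(propan-2-yl)-2,9-bis[(triethylsilyl)oxy]-15-oxabicyclo[10.2.1]pentadec-10-en-7-one
Product: 21 (1S,2R,5S,9S,10E,12S)-2,9-dihydroxy-1,5,9-trimethyl-12-(propan-2-yl)-15-oxabicyclo[10.2.1]pentadec-10-en-7-one
Conditions: HF·pyridine, pyridine, THF, 0 → 25 °C
Reagents that add atoms: none
Why: Buffered fluoride desilylation should remove both triethylsilyl ethers under conditions too mild for retro-aldol cleavage or dehydration of the tertiary β-hydroxy ketone.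

Step 17
Reactants: 21 (1S,2R,5S,9S,10E,12S)-2,9-dihydroxy-1,5,9-trimethyl-12-(propan-2-yl)-15-oxabicyclo[10.2.1]pentadec-10-en-7-one
Product: 22 (1S,2R,5S,9S,10E,12S)-9-hydroxy-1,5,9-trimethyl-7-oxo-12-(propan-2-yl)-15-oxabicyclo[10.2.1]pentadec-10-en-2-yl formate
Conditions: HCO2H, DCC, DMAP (cat.), CH2Cl2, 0 °C
Reagents that add atoms: formic acid, OC=O
Why: Steglich-type formylation should acylate only the secondary C11 hydroxyl, the tertiary allylic C4 hydroxyl being far less reactive, and the near-neutral conditions leave the β-hydroxy ketone intact.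

**Compound list**

1 | (R)-(−)-terpinen-4-ol, (1R)-4-methyl-1-(propan-2-yl)cyclohex-3-en-1-ol | CC(C)[C@]1(O)CC=C(C)CC1 | starting material
2 | (1S,2R,4R)-1,2-epoxy-p-menthan-4-ol (epoxide syn to the hydroxyl) | CC(C)[C@]1(O)C[C@H]2O[C@@]2(C)CC1 | intermediate
3 | (1S,2R,4R)-1-methyl-4-(propan-2-yl)-7-oxabicyclo[2.2.1]heptan-2-ol (2-exo-hydroxy-1,4-cineole) | CC(C)[C@]12C[C@@H](O)[C@](C)(CC1)O2 | intermediate
4 | (1S,4R)-1-methyl-4-(propan-2-yl)-7-oxabicyclo[2.2.1]heptan-2-one | CC(C)[C@]12CC(=O)[C@](C)(CC1)O2 | intermediate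
5 | trimethyl{[(1S,4S)-1-methyl-4-(propan-2-yl)-7-oxabicyclo[2.2.1]hept-2-en-2-yl]oxy}silane | CC(C)[C@]12C=C(O[Si](C)(C)C)[C@](C)(CC1)O2 | intermediate
6 | (2S,5S)-5-formyl-2-methyl-5-(propan-2-yl)oxolane-2-carboxylic acid (formyl and carboxyl cis) | CC(C)[C@]1(C=O)CC[C@@](C)(C(=O)O)O1 | intermediate
7 | (2S,5S)-2-methyl-5-[(1E)-3-oxobut-1-en-1-yl]-5-(propan-2-yl)oxolane-2-carboxylic acid | CC(C)[C@]1(/C=C/C(C)=O)CC[C@@](C)(C(=O)O)O1 | intermediate
8 | (3E)-4-[(2S,5S)-5-(1H-imidazole-1-carbonyl)-5-methyl-2-(propan-2-yl)oxolan-2-yl]but-3-en-2-one | CC(C)[C@]1(/C=C/C(C)=O)CC[C@@](C)(C(=O)n2ccnc2)O1 | intermediate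
9 | (2S,5S)-N-methoxy-N,2-dimethyl-5-[(1E)-3-oxobut-1-en-1-yl]-5-(propan-2-yl)oxolane-2-carboxamide | CC(C)[C@]1(/C=C/C(C)=O)CC[C@@](C)(C(=O)N(C)OC)O1 | intermediate
10 | (2S,5S)-5-[(1E,3S)-3-hydroxy-3-methylhexa-1,5-dien-1-yl]-N-methoxy-N,2-dimethyl-5-(propan-2-yl)oxolane-2-carboxamide | CC(C)[C@]1(/C=C/[C@@](C)(O)CC=C)CC[C@@](C)(C(=O)N(C)OC)O1 | intermediate
11 | (4-bromobut-1-yn-1-yl)trimethylsilane | C[Si](C)(C)C#CCCBr | starting material
12 | [4-(trimethylsilyl)but-3-yn-1-yl]magnesium bromide | C[Si](C)(C)C#CCC[Mg]Br | intermediate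
13 | 1-[(2S,5S)-5-[(1E,3S)-3-hydroxy-3-methylhexa-1,5-dien-1-yl]-2-methyl-5-(propan-2-yl)oxolan-2-yl]-5-(trimethylsilyl)pent-4-yn-1-one | CC(C)[C@]1(/C=C/[C@@](C)(O)CC=C)CC[C@@](C)(C(=O)CCC#C[Si](C)(C)C)O1 | intermediate
14 | (1R)-1-[(2S,5S)-5-[(1E,3S)-3-hydroxy-3-methylhexa-1,5-dien-1-yl]-2-methyl-5-(propan-2-yl)oxolan-2-yl]-5-(trimethylsilyl)pent-4-yn-1-ol | CC(C)[C@]1(/C=C/[C@@](C)(O)CC=C)CC[C@@](C)([C@H](O)CCC#C[Si](C)(C)C)O1 | intermediate
15 | (1R)-1-[(2S,5S)-5-[(1E,3S)-3-hydroxy-3-methylhexa-1,5-dien-1-yl]-2-methyl-5-(propan-2-yl)oxolan-2-yl]pent-4-yn-1-ol | CC(C)[C@]1(/C=C/[C@@](C)(O)CC=C)CC[C@@](C)([C@H](O)CCC#C)O1 | intermediate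
16 | (2S,5S)-5-methyl-2-[(1E,3S)-3-methyl-3-[(triethylsilyl)oxy]hexa-1,5-dien-1-yl]-2-(propan-2-yl)-5-[(1R)-1-[(triethylsilyl)oxy]pent-4-yn-1-yl]oxolane | CC(C)[C@]1(/C=C/[C@@](C)(O[Si](CC)(CC)CC)CC=C)CC[C@@](C)([C@H](O[Si](CC)(CC)CC)CCC#C)O1 | intermediate
17 | (3S,4E)-3-methyl-5-[(2S,5S)-5-methyl-2-(propan-2-yl)-5-[(1R)-1-[(triethylsilyl)oxy]pent-4-yn-1-yl]oxolan-2-yl]-3-[(triethylsilyl)oxy]pent-4-enal | CC(C)[C@]1(/C=C/[C@@](C)(O[Si](CC)(CC)CC)CC=O)CC[C@@](C)([C@H](O[Si](CC)(CC)CC)CCC#C)O1 | intermediate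
18 | (1S,2R,5E,9S,10E,12S)-1,5,9-trimethyl-12-(propan-2-yl)-2,9-bis[(triethylsilyl)oxy]-15-oxabicyclo[10.2.1]pentadeca-5,10-dien-7-ol (both C7 epimers of this name, i.e. C6 of the working numbers) | CC(C)[C@]12/C=C/[C@@](C)(O[Si](CC)(CC)CC)CC(O)/C=C(C)/CC[C@@H](O[Si](CC)(CC)CC)[C@](C)(CC1)O2 | intermediate
19 | (1S,2R,5E,9S,10E,12S)-1,5,9-trimethyl-12-(propan-2-yl)-2,9-bis[(triethylsilyl)oxy]-15-oxabicyclo[10.2.1]pentadeca-5,10-dien-7-one | CC(C)[C@]12/C=C/[C@@](C)(O[Si](CC)(CC)CC)CC(=O)/C=C(C)/CC[C@@H](O[Si](CC)(CC)CC)[C@](C)(CC1)O2 | intermediate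
20 | (1S,2R,5S,9S,10E,12S)-1,5,9-trimethyl-12-(propan-2-yl)-2,9-bis[(triethylsilyl)oxy]-15-oxabicyclo[10.2.1]pentadec-10-en-7-one | CC(C)[C@]12/C=C/[C@@](C)(O[Si](CC)(CC)CC)CC(=O)C[C@@H](C)CC[C@@H](O[Si](CC)(CC)CC)[C@](C)(CC1)O2 | intermediate
21 | (1S,2R,5S,9S,10E,12S)-2,9-dihydroxy-1,5,9-trimethyl-12-(propan-2-yl)-15-oxabicyclo[10.2.1]pentadec-10-en-7-one | CC(C)[C@]12/C=C/[C@@](C)(O)CC(=O)C[C@@H](C)CC[C@@H](O)[C@](C)(CC1)O2 | intermediate
22 | (1S,2R,5S,9S,10E,12S)-9-hydroxy-1,5,9-trimethyl-7-oxo-12-(propan-2-yl)-15-oxabicyclo[10.2.1]pentadec-10-en-2-yl formate | CC(C)[C@]12/C=C/[C@@](C)(O)CC(=O)C[C@@H](C)CC[C@@H](OC=O)[C@](C)(CC1)O2 | target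

**Step count and risks**

Total step count: 17. Longest linear sequence: 17 steps (1 → 22; 11 enters in step 8).

Steps most likely to fail:

Step 13 (new method). The oxidative coupling may place the aldehyde carbon on the internal alkyne carbon (13-membered ring with exocyclic alkene), intermolecular coupling or alkyne oligomerisation may outrun ring closure, or methyl may be transferred to the aldehyde before coupling. The fallback uses known chemistry, sets out from 16 and returns at 18. Negishi carboalumination of the terminal alkyne of 16 (Me3Al, Cp2ZrCl2, CH2Cl2; then I2) should give the (E)-2-methyl-1-iodoalkene F1, the monosubstituted alkene reacting far more slowly. Lemieux–Johnson cleavage as in step 12 would give the iodo aldehyde F2. Nozaki–Hiyama–Kishi macrocyclisation (CrCl2, NiCl2 (cat.), DMSO/THF, high dilution) then forms the same C6–C7 bond with retention of the alkene geometry and gives 18.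

Step 15. Hydride may be delivered to the wrong face of C8 because the flexible 14-membered enone and its resident stereocentres erode ligand control, and 1,2-reduction may compete. The fallback sets out from 18 and returns at 20, with stereocontrol from the substrate instead of the catalyst. The C6 epimers of 18 are separated and the (6S)-allylic alcohol F3 is hydrogenated with [Rh(nbd)(dppb)]BF4 and H2 in CH2Cl2. In F3, 1,3-allylic strain between C6 and the C8 methyl holds the C6–H in the alkene plane, so the hydroxyl-bound rhodium should deliver hydrogen to the face that gives 8S, forming the saturated alcohol F4. Ley–Griffith oxidation of F4 gives 20. The (6R)-epimer of 18 is returned through 19 (step 14) and Luche reduction (NaBH4, CeCl3·7H2O) to the mixture 18.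

Step 7. Facial selectivity at the C4 ketone may be low, because the bulky quaternary C1 next to the alkene can disturb the ordered transition state on the chiral boronate. The fallback sets out from 9 and returns at 10, securing C4 by separation instead of reagent control. Indium-mediated Barbier allylation (allyl bromide, In, THF/H2O) leaves the Weinreb amide alone and gives 10 together with its C4 epimer F5. The two are diastereomers and are separated by chromatography.

Further compounds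
F1 | step 13 | (2S,5S)-5-[(1R,5E)-6-iodo-5-methyl-1-[(triethylsilyl)oxy]hex-5-en-1-yl]-5-methyl-2-[(1E,3S)-3-methyl-3-[(triethylsilyl)oxy]hexa-1,5-dien-1-yl]-2-(propan-2-yl)oxolane | CC(C)[C@]1(/C=C/[C@@](C)(O[Si](CC)(CC)CC)CC=C)CC[C@@](C)([C@H](O[Si](CC)(CC)CC)CC/C(C)=C/I)O1
F2 | step 13 | (3S,4E)-5-[(2S,5S)-5-[(1R,5E)-6-iodo-5-methyl-1-[(triethylsilyl)oxy]hex-5-en-1-yl]-5-methyl-2-(propan-2-yl)oxolan-2-yl]-3-methyl-3-[(triethylsilyl)oxy]pent-4-enal | CC(C)[C@]1(/C=C/[C@@](C)(O[Si](CC)(CC)CC)CC=O)CC[C@@](C)([C@H](O[Si](CC)(CC)CC)CC/C(C)=C/I)O1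
F3 | step 15 | (1S,2R,5E,7S,9S,10E,12S)-1,5,9-trimethyl-12-(propan-2-yl)-2,9-bis[(triethylsilyl)oxy]-15-oxabicyclo[10.2.1]pentadeca-5,10-dien-7-ol | CC(C)[C@]12/C=C/[C@@](C)(O[Si](CC)(CC)CC)C[C@H](O)/C=C(C)/CC[C@@H](O[Si](CC)(CC)CC)[C@](C)(CC1)O2
F4 | step 15 | (1S,2R,5S,7R,9S,10E,12S)-1,5,9-trimethyl-12-(propan-2-yl)-2,9-bis[(triethylsilyl)oxy]-15-oxabicyclo[10.2.1]pentadec-10-en-7-ol | CC(C)[C@]12/C=C/[C@@](C)(O[Si](CC)(CC)CC)C[C@H](O)C[C@@H](C)CC[C@@H](O[Si](CC)(CC)CC)[C@](C)(CC1)O2
F5 | step 7 | (2S,5S)-5-[(1E,3R)-3-hydroxy-3-methylhexa-1,5-dien-1-yl]-N-methoxy-N,2-dimethyl-5-(propan-2-yl)oxolane-2-carboxamide | CC(C)[C@]1(/C=C/[C@](C)(O)CC=C)CC[C@@](C)(C(=O)N(C)OC)O1
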